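Numbering: ring C1(H)–C2–C3=C4(Me)–C5–C6–C7=C8(C20H2OH)–C9–C10–C11=C12(Me)–C13–C14–C1; side chain C15(Me)=C16–C17–C18=C19Me2 on C1.
Retrosynthesis cuts C13–C14 (opens the 14-membered ring), then C8–C9 (splits the chain into a C1–C8/C14–C20 alkynol and a C9–C13 Grignard reagent), then C8–C20, C1–C2, C7≡C8 and C16–C17/C15–CH3.
Enabling feature: the ring alkene C7=C8 is a 2-substituted allylic alcohol with C20H2OH trans to C6 and C9 cis to C6, which is the outcome of adding C9 and H anti across a C7≡C8 2-alkyn-1-ol.
Forward: the chain is joined at C1–C2 (step 8), C8–C20 (step 11) and C8–C9 (step 15); the only ring closes last at C13–C14 by alkylation of a C14 sulfonyl carbanion with the C13 allylic bromide (step 20).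
Stereochemistry: C1 (R) from an (R)-4-benzyloxazolidinone-controlled enolate alkylation; 3Z from neryl acetate; 15E from syn-carboalumination; 11E from SeO2 oxidation; 7E from chelate-enforced anti-carbomagnesiation.

Key step: step 15

Remark: the sulfur of 31 and C14 of 36 are stereogenic but arise as mixtures that converge in the next step, so they are left undefined; neryl acetate is used as the commercial form of the nerol unit, and descriptive names of late compounds use the target numbering above.

Step 1
Reactants: 1 but-3-yn-1-ol; 2 1-bromo-3-methylbut-2-ene (prenyl bromide)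
Product: 4 (3E)-3,7-dimethylocta-3,6-dien-1-ol, via alkenylalane 3 (not isolated)
Conditions: Me3Al (3 equiv), Cp2ZrCl2 (0.25 equiv), CH2Cl2, 0 °C → rt; then 2, Pd(PPh3)4 (3 mol%), THF, 0 °C → rt; aqueous work-up
Reagents that add atoms: trimethylaluminium, C[Al](C)C
Why: Zirconium-catalysed Negishi carboalumination adds methyl and aluminium syn across the terminal alkyne (methyl to C15, aluminium to C16), and palladium-catalysed cross-coupling of the alkenylalane with the primary carbon of the allylic bromide should then give the E-trisubstituted skipped diene with retention.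

Step 2
Reactants: 4 (3E)-3,7-dimethylocta-3,6-dien-1-ol
Product: 6 (3E)-3,7-dimethylocta-3,6-dienoic acid, via aldehyde 5 (not isolated)
Conditions: 2,2,6,6-tetramethylpiperidin-1-oxyl (TEMPO, 0.2 equiv), PhI(OAc)2 (2.2 equiv), MeCN/H2O 1:1, rt
Reagents that add atoms: water, O
Why: The nitroxyl-catalysed oxidation with PhI(OAc)2 in aqueous acetonitrile takes the primary alcohol through the aldehyde hydrate to the acid under near-neutral conditions that should leave the trisubstituted alkenes in place and out of conjugation.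

Step 3
Reactants: 6 (3E)-3,7-dimethylocta-3,6-dienoic acid; 7 (4R)-4-benzyl-1,3-oxazolidin-2-one
Product: 9 (4R)-4-benzyl-3-[(3E)-3,7-dimethylocta-3,6-dienoyl]-1,3-oxazolidin-2-one, via mixed pivalic anhydride 8 (not isolated)
Conditions: t-BuCOCl, Et3N, THF, −20 °C; then 7, LiCl, −20 °C → rt
Reagents that add atoms: none
Why: N-acylation of the oxazolidinone through the mixed pivalic anhydride with LiCl/Et3N activation is a standard mild procedure that needs no strong base and so should not conjugate the β,γ-unsaturated acyl group.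

Step 4
Reactants: 10 neryl acetate
Product: 11 (2Z)-5-(3,3-dimethyloxiran-2-yl)-3-methylpent-2-en-1-yl acetate (racemic at the oxirane carbon)
Conditions: 3-chloroperbenzoic acid (1.05 equiv), CH2Cl2, 0 °C
Reagents that add atoms: 3-chloroperbenzoic acid, OOC(=O)c1cccc(Cl)c1
Why: Prilezhaev epoxidation is expected to take the more electron-rich terminal alkene, the other one being deactivated by the allylic acetoxy group.

Step 5
Reactants: 11 (2Z)-5-(3,3-dimethyloxiran-2-yl)-3-methylpent-2-en-1-yl acetate
Product: 13 (2Z)-3-methyl-6-oxohex-2-en-1-yl acetate, via diol 12 (not isolated)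
Conditions: H5IO6, THF/H2O, 0 °C
Reagents that add atoms: none
Why: Periodic acid opens the epoxide with water at its tertiary carbon and cleaves the resulting glycol (Malaprade cleavage), so the aldehyde keeps the epoxide oxygen while the gem-dimethyl carbon leaves as acetone.

Step 6
Reactants: 13 (2Z)-3-methyl-6-oxohex-2-en-1-yl acetate
Product: 15 (2Z)-3-methylhept-2-en-6-yn-1-ol, via enynyl acetate 14 (not isolated)
Conditions: dimethyl (1-diazo-2-oxopropyl)phosphonate, K2CO3, MeOH, 0 °C → rt
Reagents that add atoms: dimethyl (1-diazo-2-oxopropyl)phosphonate, CC(=O)C(=[N+]=[N-])P(=O)(OC)OC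
Why: Ohira–Bestmann (Seyferth–Gilbert) homologation converts the aldehyde into the terminal alkyne with one added carbon (C8), and the same K2CO3/MeOH medium transesterifies the acetate, so the free Z-allylic alcohol should result in one operation.

Step 7
Reactants: 15 (2Z)-3-methylhept-2-en-6-yn-1-ol
Product: 16 (5Z)-7-bromo-5-methylhept-5-en-1-yne
Conditions: CBr4, PPh3, CH2Cl2, 0 °C; used without storage
Reagents that add atoms: carbon tetrabromide, BrC(Br)(Br)Br
Why: Appel bromination converts the primary allylic alcohol into the bromide under neutral, cold conditions that should preserve the Z geometry and the terminal alkyne.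

Step 8
Reactants: 9 (4R)-4-benzyl-3-[(3E)-3,7-dimethylocta-3,6-dienoyl]-1,3-oxazolidin-2-one; 16 (5Z)-7-bromo-5-methylhept-5-en-1-yne
Product: 18 (4R)-4-benzyl-3-[(2R,4Z)-5-methyl-2-[(2E)-6-methylhepta-2,5-dien-2-yl]non-4-en-8-ynoyl]-1,3-oxazolidin-2-one, via sodium enolate 17 (not isolated)
Conditions: NaN(SiMe3)2 (1.05 equiv), THF, −78 °C; then 16 (1.5 equiv), −78 → −40 °C
Reagents that add atoms: none
Why: In this Evans asymmetric alkylation the chelated sodium Z-dienolate should be alkylated at its α-carbon (C1) by the allylic bromide on the face opposite the benzyl group of the (R)-auxiliary, which sets C1 in the configuration that becomes 1R in the target while C15=C16 stays E and out of conjugation.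

Step 9
Reactants: 18 alkylated imide
Product: 19 (2R,4Z)-5-methyl-2-[(2E)-6-methylhepta-2,5-dien-2-yl]non-4-en-8-yn-1-ol
Conditions: LiBH4, H2O (1 equiv), Et2O, 0 °C
Reagents that add atoms: none
Why: Hydride reduction of the exocyclic imide carbonyl releases the primary alcohol (C14) and the intact auxiliary without touching alkenes or alkyne, and the cold, weakly basic medium should not epimerise C1.

Step 10
Reactants: 19 (2R,4Z)-5-methyl-2-[(2E)-6-methylhepta-2,5-dien-2-yl]non-4-en-8-yn-1-ol
Product: 20 [(2R,4Z)-5-methyl-2-[(2E)-6-methylhepta-2,5-dien-2-yl]non-4-en-8-yn-1-yl](phenyl)sulfane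
Conditions: PhSSPh, n-Bu3P, pyridine, rt
Reagents that add atoms: diphenyl disulfide, c1ccc(SSc2ccccc2)cc1
Why: The Hata reaction turns the primary alcohol into the phenyl thioether by SN2 displacement of an alkoxyphosphonium ion, giving a Grignard-stable precursor of the C14 sulfone used later for ring closure.

Step 11
Reactants: 20 phenyl thioether
Product: 22 fragment 1 (6Z,9R)-6-methyl-9-[(2E)-6-methylhepta-2,5-dien-2-yl]-10-(phenylsulfanyl)dec-6-en-2-yn-1-ol, via lithium acetylide 21 (not isolated)
Conditions: n-BuLi (1.05 equiv), THF, −78 °C; then (CH2O)n, −78 °C → rt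
Reagents that add atoms: formaldehyde (as paraformaldehyde), C=O
Why: Deprotonation of the terminal alkyne and addition of the acetylide to formaldehyde is the standard hydroxymethylation, which installs C20 and the free propargylic hydroxyl that directs the next fragment union.

Step 12
Reactants: 23 5-bromo-2-methylpent-2-ene
Product: 24 (2E)-5-bromo-2-methylpent-2-en-1-ol
Conditions: SeO2 (0.3 equiv), t-BuOOH (2 equiv), CH2Cl2, 0 °C → rt
Reagents that add atoms: tert-butyl hydroperoxide, CC(C)(C)OO (oxygen relayed through selenium dioxide, O=[Se]=O)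
Why: Catalytic SeO2 allylic oxidation (ene reaction then [2,3]-sigmatropic shift) is selective for the E-methyl group of a gem-dimethyl trisubstituted alkene and should give the E-allylic alcohol with the primary bromide untouched.

Step 13
Reactants: 24 (2E)-5-bromo-2-methylpent-2-en-1-ol
Product: 25 [(2E)-5-bromo-2-methylpent-2-en-1-yl]oxy(tert-butyl)dimethylsilane
Conditions: t-BuMe2SiCl, imidazole, CH2Cl2, 0 °C → rt
Reagents that add atoms: tert-butyldimethylsilyl chloride, CC(C)(C)[Si](C)(C)Cl
Why: Standard silylation of a primary allylic alcohol gives an ether that tolerates Grignard formation and can later be removed selectively beside a tert-butyldiphenylsilyl ether.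

Step 14
Reactants: 25 bromo silyl ether
Product: 26 fragment 2 [(3E)-5-(tert-butyldimethylsilyloxy)-4-methylpent-3-en-1-yl]magnesium bromide (titrated THF solution; used at once)
Conditions: Mg turnings, THF, rt
Reagents that add atoms: magnesium, [Mg]
Why: Magnesium insertion into the primary homoallylic C–Br bond is a routine Grignard formation, and keeping the solution at or below room temperature should hold back cyclisation to a cyclopropylcarbinyl species.

Step 15
Reactants: 22 fragment 1 (alkynol); 26 fragment 2 (Grignard reagent)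
Product: 29 coupled acyclic allylic alcohol (1R,3Z,7E,11E,15E; C13 OTBS; C14 SPh; free C20 hydroxyl), via bromomagnesium alkoxide 27 (not isolated), via oxamagnesacycle 28 (not isolated)
Conditions: 22, EtMgBr (1.0 equiv), THF, 0 °C; then CuI (15 mol%), 26 (2.5 equiv), THF/Et2O, −10 °C → rt; aq. NH4Cl
Reagents that add atoms: none
Why: EtMgBr first converts 22 into the alkoxide 27; an organocopper species formed from 26 and catalytic CuI then transfers its primary alkyl carbon (C9) to C8, the alkyne carbon next to the carbinol, while magnesium ends on C7 on the opposite face, where it closes the five-membered oxamagnesacycle 28 with the alkoxide oxygen, and aqueous NH4Cl replaces C7–Mg by C7–H with retention. The closest known reaction type is the copper-catalysed anti-carbomagnesiation of 2-alkyn-1-ols by alkyl Grignard reagents. No ring of the target is closed and no stereocentre is formed; the only ring involved is the transient chelate, closed by O–Mg coordination in a five-membered array. The step needs regioselectivity (carbon to C8, not C7) and anti stereoselectivity (C9 cis to C6, C20H2OH trans to C6), and both follow from the same chelate, because only anti addition with magnesium on C7 lets the metal reach the alkoxide. The thioether, silyl ether and trisubstituted alkenes offer no competing electrophile, and an alkyne precursor has no C7=C8 geometry to lose before the addition. An excess of 26 is planned because it is three steps from a commercial bromide.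

Step 16
Reactants: 29 coupled allylic alcohol
Product: 30 C20 tert-butyldiphenylsilyl ether of 29
Conditions: t-BuPh2SiCl, imidazole, CH2Cl2, rt
Reagents that add atoms: tert-butyldiphenylsilyl chloride, CC(C)(C)[Si](Cl)(c1ccccc1)c1ccccc1
Why: Silylation of the primary allylic alcohol gives an ether that should survive the acid-mediated TBS removal, the strong base of the ring closure and the reductive desulfonylation.

Step 17
Reactants: 30 bis-silyl ether thioether
Product: 32 C14 phenyl sulfone, via sulfoxide 31 (not isolated)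
Conditions: (NH4)6Mo7O24·4H2O (10 mol%), 30% H2O2, EtOH, 0 °C → rt
Reagents that add atoms: hydrogen peroxide, OO
Why: Molybdate-catalysed peroxide oxidation takes the thioether through the sulfoxide to the sulfone and is chemoselective for sulfur over trisubstituted alkenes, the allylic hydroxyl having been silylated first to exclude hydroxyl-directed epoxidation.

Step 18
Reactants: 32 C14 phenyl sulfone
Product: 33 C13 allylic alcohol (C20 OTBDPS retained)
Conditions: pyridinium p-toluenesulfonate (0.2 equiv), EtOH, rt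
Reagents that add atoms: none
Why: Mild acid-catalysed ethanolysis cleaves the primary TBS ether much faster than the bulkier, more acid-stable tert-butyldiphenylsilyl ether, so only the C13 hydroxyl should be unmasked.

Step 19
Reactants: 33 C13 allylic alcohol
Product: 34 C13 allylic bromide
Conditions: CBr4, PPh3, CH2Cl2, −20 → 0 °C
Reagents that add atoms: carbon tetrabromide, BrC(Br)(Br)Br
Why: Appel bromination converts the primary allylic alcohol into the allylic bromide without allylic transposition, the sulfone and silyl ether being inert.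

Step 20
Reactants: 34 C13 allylic bromide
Product: 36 macrocyclic C14 phenyl sulfone (14-membered ring; C20 OTBDPS; C14 epimers), via lithium sulfonyl carbanion 35 (not isolated)
Conditions: LiN(i-Pr)2 (1.5 equiv), THF (0.002 M), slow addition of 34 at −78 °C, then → 0 °C
Reagents that add atoms: none
Why: Intramolecular SN2 alkylation of an α-sulfonyl carbanion by a primary allylic bromide under high dilution closes the 14-membered ring at C13–C14, a macrocyclisation mode established for cembrane-type rings with stabilised carbanions and allylic halides, and the C14 epimers formed are merged in the next step.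

Step 21
Reactants: 36 macrocyclic sulfone
Product: 37 C20 tert-butyldiphenylsilyl ether of the target
Conditions: Na/Hg (6% Na), Na2HPO4, MeOH/THF, −20 °C → rt
Reagents that add atoms: none
Why: Buffered sodium amalgam cleaves the C14–S bond by electron transfer (reductive desulfonylation), and because C14 is not allylic no alkene should migrate or change geometry.

Step 22
Reactants: 37 silyl ether of the target
Product: 38 CNP0355114.1 (1R,3Z,7E,11E)-8-(hydroxymethyl)-4,12-dimethyl-1-[(2E)-6-methylhepta-2,5-dien-2-yl]cyclotetradeca-3,7,11-triene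
Conditions: Bu4NF, THF, 0 °C → rt
Reagents that add atoms: none
Why: Fluoride-mediated desilylation liberates the primary allylic alcohol under conditions that should leave the four trisubstituted alkenes and C1 untouched.

Compound list
1 | but-3-yn-1-ol | C#CCCO | starting material
2 | 1-bromo-3-methylbut-2-ene (prenyl bromide) | CC(C)=CCBr | starting material
3 | dimethyl[(1E)-4-(dimethylalumanyloxy)-2-methylbut-1-en-1-yl]alumane | C[Al](C)/C=C(\C)CCO[Al](C)C | intermediate
4 | (3E)-3,7-dimethylocta-3,6-dien-1-ol | CC(C)=CC/C=C(\C)CCO | intermediate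
5 | (3E)-3,7-dimethylocta-3,6-dienal | CC(C)=CC/C=C(\C)CC=O | intermediate
6 | (3E)-3,7-dimethylocta-3,6-dienoic acid | CC(C)=CC/C=C(\C)CC(O)=O | intermediate
7 | (4R)-4-benzyl-1,3-oxazolidin-2-one | O=C1N[C@H](Cc2ccccc2)CO1 | starting material
8 | (3E)-3,7-dimethylocta-3,6-dienoic pivalic anhydride | CC(C)=CC/C=C(\C)CC(=O)OC(=O)C(C)(C)C | intermediate
9 | (4R)-4-benzyl-3-[(3E)-3,7-dimethylocta-3,6-dienoyl]-1,3-oxazolidin-2-one | CC(C)=CC/C=C(\C)CC(=O)N1[C@H](Cc2ccccc2)COC1=O | intermediate
10 | neryl acetate, (2Z)-3,7-dimethylocta-2,6-dien-1-yl acetate | CC(C)=CCC/C(C)=C\COC(C)=O | starting material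
11 | (2Z)-5-(3,3-dimethyloxiran-2-yl)-3-methylpent-2-en-1-yl acetate (racemic oxirane) | CC(=O)OC/C=C(/C)CCC1OC1(C)C | intermediate
12 | (2Z)-6,7-dihydroxy-3,7-dimethyloct-2-en-1-yl acetate | CC(=O)OC/C=C(/C)CCC(O)C(C)(C)O | intermediate
13 | (2Z)-3-methyl-6-oxohex-2-en-1-yl acetate | CC(=O)OC/C=C(/C)CCC=O | intermediate
14 | (2Z)-3-methylhept-2-en-6-yn-1-yl acetate | CC(=O)OC/C=C(/C)CCC#C | intermediate
15 | (2Z)-3-methylhept-2-en-6-yn-1-ol | OC/C=C(/C)CCC#C | intermediate
16 | (5Z)-7-bromo-5-methylhept-5-en-1-yne | BrC/C=C(/C)CCC#C | intermediate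
17 | sodium (Z)-dienolate of imide 9 | [Na+].[O-]/C(=C\C(C)=C\CC=C(C)C)N1[C@H](Cc2ccccc2)COC1=O | intermediate
18 | (4R)-4-benzyl-3-[(2R,4Z)-5-methyl-2-[(2E)-6-methylhepta-2,5-dien-2-yl]non-4-en-8-ynoyl]-1,3-oxazolidin-2-one | C#CCC/C(C)=C\C[C@@H](C(=O)N1[C@H](Cc2ccccc2)COC1=O)/C(C)=C/CC=C(C)C | intermediate
19 | (2R,4Z)-5-methyl-2-[(2E)-6-methylhepta-2,5-dien-2-yl]non-4-en-8-yn-1-ol | C#CCC/C(C)=C\C[C@@H](CO)/C(C)=C/CC=C(C)C | intermediate
20 | [(2R,4Z)-5-methyl-2-[(2E)-6-methylhepta-2,5-dien-2-yl]non-4-en-8-yn-1-yl](phenyl)sulfane | C#CCC/C(C)=C\C[C@@H](CSc1ccccc1)/C(C)=C/CC=C(C)C | intermediate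
21 | lithium acetylide of 20 | [Li+].[C-]#CCC/C(C)=C\C[C@@H](CSc1ccccc1)/C(C)=C/CC=C(C)C | intermediate
22 | fragment 1, (6Z,9R)-6-methyl-9-[(2E)-6-methylhepta-2,5-dien-2-yl]-10-(phenylsulfanyl)dec-6-en-2-yn-1-ol | OCC#CCC/C(C)=C\C[C@@H](CSc1ccccc1)/C(C)=C/CC=C(C)C | intermediate
23 | 5-bromo-2-methylpent-2-ene | CC(C)=CCCBr | starting material
24 | (2E)-5-bromo-2-methylpent-2-en-1-ol | OC/C(C)=C/CCBr | intermediate
25 | [(2E)-5-bromo-2-methylpent-2-en-1-yl]oxy(tert-butyl)dimethylsilane | CC(C)(C)[Si](C)(C)OC/C(C)=C/CCBr | intermediate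
26 | fragment 2, [(3E)-5-(tert-butyldimethylsilyloxy)-4-methylpent-3-en-1-yl]magnesium bromide | CC(C)(C)[Si](C)(C)OC/C(C)=C/CC[Mg]Br | intermediate
27 | bromomagnesium alkoxide of 22 | Br[Mg]OCC#CCC/C(C)=C\C[C@@H](CSc1ccccc1)/C(C)=C/CC=C(C)C | intermediate
28 | 2,5-dihydro-1,2-oxamagnesole chelate (Mg on C7; C9–C13 chain on C8; C6–C1 chain on C7) | CC(C)(C)[Si](C)(C)OC/C(C)=C/CCC1=C(CC/C(C)=C\C[C@@H](CSc2ccccc2)/C(C)=C/CC=C(C)C)[Mg]OC1 | intermediate
29 | coupled acyclic allylic alcohol (1R,3Z,7E,11E,15E; C13 OTBS; C14 SPh; C20 OH) | CC(C)(C)[Si](C)(C)OC/C(C)=C/CC/C(CO)=C\CC/C(C)=C\C[C@@H](CSc1ccccc1)/C(C)=C/CC=C(C)C | intermediate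
30 | C20 tert-butyldiphenylsilyl ether of 29 | CC(C)(C)[Si](C)(C)OC/C(C)=C/CC/C(CO[Si](c1ccccc1)(c1ccccc1)C(C)(C)C)=C\CC/C(C)=C\C[C@@H](CSc1ccccc1)/C(C)=C/CC=C(C)C | intermediate
31 | C14 phenyl sulfoxide of 30 (sulfur epimers) | CC(C)(C)[Si](C)(C)OC/C(C)=C/CC/C(CO[Si](c1ccccc1)(c1ccccc1)C(C)(C)C)=C\CC/C(C)=C\C[C@@H](CS(=O)c1ccccc1)/C(C)=C/CC=C(C)C | intermediate
32 | C14 phenyl sulfone (C13 OTBS; C20 OTBDPS) | CC(C)(C)[Si](C)(C)OC/C(C)=C/CC/C(CO[Si](c1ccccc1)(c1ccccc1)C(C)(C)C)=C\CC/C(C)=C\C[C@@H](CS(=O)(=O)c1ccccc1)/C(C)=C/CC=C(C)C | intermediate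
33 | C13 allylic alcohol (C14 SO2Ph; C20 OTBDPS) | OC/C(C)=C/CC/C(CO[Si](c1ccccc1)(c1ccccc1)C(C)(C)C)=C\CC/C(C)=C\C[C@@H](CS(=O)(=O)c1ccccc1)/C(C)=C/CC=C(C)C | intermediate
34 | C13 allylic bromide (C14 SO2Ph; C20 OTBDPS) | BrC/C(C)=C/CC/C(CO[Si](c1ccccc1)(c1ccccc1)C(C)(C)C)=C\CC/C(C)=C\C[C@@H](CS(=O)(=O)c1ccccc1)/C(C)=C/CC=C(C)C | intermediate
35 | lithium C14 sulfonyl carbanion of 34 | [Li+].BrC/C(C)=C/CC/C(CO[Si](c1ccccc1)(c1ccccc1)C(C)(C)C)=C\CC/C(C)=C\C[C@@H]([CH-]S(=O)(=O)c1ccccc1)/C(C)=C/CC=C(C)C | intermediate
36 | macrocyclic C14 phenyl sulfone (1R,3Z,7E,11E; C20 OTBDPS; C14 epimers) | CC(C)=CC/C=C(\C)[C@H]1C/C=C(/C)CC/C=C(/CO[Si](c2ccccc2)(c2ccccc2)C(C)(C)C)CC/C=C(\C)CC1S(=O)(=O)c1ccccc1 | intermediate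
37 | C20 tert-butyldiphenylsilyl ether of the target | CC(C)=CC/C=C(\C)[C@H]1C/C=C(/C)CC/C=C(/CO[Si](c2ccccc2)(c2ccccc2)C(C)(C)C)CC/C=C(\C)CC1 | intermediate
38 | CNP0355114.1, (1R,3Z,7E,11E)-8-(hydroxymethyl)-4,12-dimethyl-1-[(2E)-6-methylhepta-2,5-dien-2-yl]cyclotetradeca-3,7,11-triene | CC(C)=CC/C=C(\C)[C@H]1C/C=C(/C)CC/C=C(/CO)CC/C=C(\C)CC1 | target

Total step count: 22.
Longest linear sequence: 16 steps (10 → 38 through steps 4–11 and 15–22).

Steps most likely to fail

1. Step 15. The functionalised Grignard reagent may be used up faster than it adds. Carbocupration of the internal alkyne may be slow at the temperature the reagent tolerates, and the reagent may cyclise to a cyclopropylcarbinyl species that expels the allylic silyloxy group or homocouple on copper. Chelate control may also be incomplete, so that syn addition or attack at C7 competes. Fallback, from 22 and returning to 29: the C8–C9 bond is made in stages that give the same geometry. Hydroxyl-directed trans-hydrostannation of 22 ([Cp*RuCl]4 cat., Bu3SnH, CH2Cl2, rt) should place tin on C8 and hydrogen on C7 anti to it, giving the (Z)-2-(tributylstannyl) allylic alcohol F1. Iododestannylation (I2, CH2Cl2, 0 °C) gives the (Z)-2-iodo allylic alcohol F2. Reagent 26 is transmetalated with ZnBr2 to the alkylzinc bromide F3, which does not cyclise. An excess of F3 is then joined to F2 by Negishi coupling (PdCl2(dppf) cat., THF, 40 °C) with retention of the alkene geometry, which gives 29.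

2. Step 20. Intermolecular alkylation may outrun the slow 14-membered closure, the base may trigger 1,4-elimination of the allylic bromide, or the carbanion may close in the SN2′ sense. Fallback, from 32 and returning to 36: the closure is changed to a neutral palladium-catalysed allylic alkylation with a doubly stabilised nucleophile. Sulfone 32 is C-acylated at C14 (LiN(i-Pr)2, 2.2 equiv, then ClCO2Me, THF, −78 °C) to the methyl α-sulfonyl ester F4. The TBS ether is removed (pyridinium p-toluenesulfonate, EtOH) to give the allylic alcohol F5, which is converted (ClCO2Me, pyridine, CH2Cl2, 0 °C) into the allylic methyl carbonate F6. Tsuji–Trost cyclisation (Pd(PPh3)4 cat., THF, 65 °C, slow addition) should attack the unsubstituted allyl terminus C13 and give the macrocyclic sulfonyl ester F7. Krapcho demethoxycarbonylation (LiCl, wet DMSO, 140 °C) then gives 36.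

3. Step 8. The delocalised dienolate may alkylate at C16 instead of C1, lose the E geometry of C15=C16 by rotation, or give a product that drifts into conjugation or epimerises; facial selectivity with the bulky α-alkenyl group may also be lower than for simple acyl imides. Fallback, from 6 (with 16) and returning to 19: the covalent auxiliary is replaced by a chiral base. Acid 6 is converted into its dilithium enediolate with n-BuLi in the presence of a C2-symmetric chiral tetramine (1-phenyl-2-piperidinoethylamine units joined at nitrogen by a propane-1,3-diyl tether, used as its dilithium amide; THF, −78 °C) and alkylated at the α-carbon with 16. This type of direct enantioselective alkylation is known for β,γ-unsaturated acids, and the enantiomer of the amine that leads to the 2R acid is chosen. The product is (2R,4Z)-5-methyl-2-[(2E)-6-methylhepta-2,5-dien-2-yl]non-4-en-8-ynoic acid F8. Reduction with LiAlH4 (THF, 0 °C) gives 19.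

Further compounds
F1 | step 15 | (Z)-2-(tributylstannyl) allylic alcohol from 22 (tin on C8; hydrogen on C7) | OC/C([Sn](CCCC)(CCCC)CCCC)=C/CC/C(C)=C\C[C@@H](CSc1ccccc1)/C(C)=C/CC=C(C)C
F2 | step 15 | (Z)-2-iodo allylic alcohol (iodine on C8) | OC/C(I)=C/CC/C(C)=C\C[C@@H](CSc1ccccc1)/C(C)=C/CC=C(C)C
F3 | step 15 | [(3E)-5-(tert-butyldimethylsilyloxy)-4-methylpent-3-en-1-yl]zinc bromide | CC(C)(C)[Si](C)(C)OC/C(C)=C/CC[Zn]Br
F4 | step 20 | methyl α-sulfonyl ester, 32 carrying CO2Me on C14 (C14 epimers) | CC(C)(C)[Si](C)(C)OC/C(C)=C/CC/C(CO[Si](c1ccccc1)(c1ccccc1)C(C)(C)C)=C\CC/C(C)=C\C[C@@H](C(C(=O)OC)S(=O)(=O)c1ccccc1)/C(C)=C/CC=C(C)C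
F5 | step 20 | C13 allylic alcohol of F4 | OC/C(C)=C/CC/C(CO[Si](c1ccccc1)(c1ccccc1)C(C)(C)C)=C\CC/C(C)=C\C[C@@H](C(C(=O)OC)S(=O)(=O)c1ccccc1)/C(C)=C/CC=C(C)C
F6 | step 20 | C13 allylic methyl carbonate of F5 | COC(=O)OC/C(C)=C/CC/C(CO[Si](c1ccccc1)(c1ccccc1)C(C)(C)C)=C\CC/C(C)=C\C[C@@H](C(C(=O)OC)S(=O)(=O)c1ccccc1)/C(C)=C/CC=C(C)C
F7 | step 20 | macrocyclic C14 methoxycarbonyl phenyl sulfone (C14 epimers) | CC(C)=CC/C=C(\C)[C@H]1C/C=C(/C)CC/C=C(/CO[Si](c2ccccc2)(c2ccccc2)C(C)(C)C)CC/C=C(\C)CC1(C(=O)OC)S(=O)(=O)c1ccccc1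
F8 | step 8 | (2R,4Z)-5-methyl-2-[(2E)-6-methylhepta-2,5-dien-2-yl]non-4-en-8-ynoic acid | C#CCC/C(C)=C\C[C@@H](C(O)=O)/C(C)=C/CC=C(C)C
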